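**Retrosynthetic overview** (dioxane numbering used throughout: O1–O2–C3(OH)–C4(CH3, lactone O)–C5H2–C6(CH3, side chain))

1. The 1,2-dioxan-3-ol is taken back to a cyclobutanol by removing O2 and joining C3 to C6 (forward: aerobic Co(acac)2 ring expansion, last step); the γ-lactone is taken back to an acetate on the C4 oxygen and a C3 ketone (intramolecular aldol).
2. The cyclobutane C3–C4–C5–C6 is cut at C3–C4 and C5–C6 into an enone C=C (C3 = α-carbon, C6 = β-carbon) and allene (C4 = central carbon; C5 and the C4 methyl = its termini): a [2+2] photocycloaddition.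
3. Enabling feature: C3, C6 and the first four side-chain carbons [CH2–CH(CH3)–CH2–CH2] close a six-membered ring, (S)-3,5-dimethylcyclohex-2-en-1-one. This temporary ring is the chromophore; its methyl stereocentre (the side-chain stereocentre) steers the photoaddition and, through it, C4; a Baeyer–Villiger oxidation later opens it and puts the hemiketal oxygen on C3.
4. The side chain is finished from the Baeyer–Villiger lactone carbonyl carbon (methylenation, hydroboration, B-alkyl Suzuki coupling with an (E)-vinyl iodide).
5. Ring order: cyclohexenone (temporary) → cyclobutane (photochemical) → seven-membered lactone (temporary) → γ-lactone → 1,2-dioxane.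

Key step: step 3

Remark: in step 2 the cinchona-derived primary amine is used in the pseudoenantiomeric series that delivers the (S)-enone (9-amino-9-deoxy-epi-quinine or its quinidine-derived counterpart).

**Route**

Step 1
Reactants: 1 3-methylpentanedioic acid (3-methylglutaric acid)
Product: 2 4-methylheptane-2,6-dione
Conditions: MeLi (4.4 equiv), THF, 0 → 25 °C; inverse quench into cold aq. HCl
Reagents that add atoms: methyllithium, [Li]C
Why: Addition of an organolithium to a lithium carboxylate stops at the dilithio gem-diolate and gives the methyl ketone at both termini on hydrolysis (ketone synthesis from carboxylic acids); the product is achiral.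

Step 2
Reactants: 2 4-methylheptane-2,6-dione
Product: 3 (S)-3,5-dimethylcyclohex-2-en-1-one
Conditions: 9-amino-9-deoxy-epi-quinine (20 mol %), AcOH (60 mol %), toluene, −15 °C
Reagents that add atoms: none
Why: Primary-amine (enamine/iminium) catalysed desymmetrising intramolecular aldol condensation of a 4-substituted heptane-2,6-dione, a known entry to 5-substituted 3-methylcyclohex-2-enones; the catalyst tells the two enantiotopic acetonyl arms apart and so sets the methyl-bearing stereocentre, which becomes the side-chain stereocentre of the target.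

Step 3
Reactants: 3 (S)-3,5-dimethylcyclohex-2-en-1-one; 4 propadiene (allene)
Product: 5 (1S,4S,6R)-4,6-dimethyl-8-methylidenebicyclo[4.2.0]octan-2-one (cis-fused; four-membered ring anti to the 4-methyl group)
Conditions: hν (Hg lamp, uranium-glass filter, λ > 330 nm), allene (10 equiv), THF, −78 °C; then basic Al2O3, 25 °C
Reagents that add atoms: none
Why: Excitation of the enone and intersystem crossing give the triplet, whose α-carbon (C3) bonds to the central allene carbon (C4) to give a 1,4-biradical (tertiary alkyl radical at C6, 2-substituted allyl radical), and after spin inversion C6 recombines with the allyl terminus C5, so that the C3–C4 and C5–C6 bonds are both made in this one operation. The closest known reaction type is the enone–allene [2+2] photocycloaddition, long established for 3-methylcyclohex-2-enones. The only ring closed is the cyclobutane, by 1,4-biradical collapse (formally a [2π+2π] addition across the enone C=C); any trans-fused adduct is epimerised at the enolisable ring-fusion carbon on basic Al2O3 to the cis-fused bicycle. Of the two new stereocentres, C6 is controlled by the resident methyl-bearing stereocentre: the relaxed triplet has a pyramidal β-carbon that bonds axially in the half-chair in which that methyl is equatorial, which puts the four-membered ring on the face anti to it, and C3 follows from the cis ring fusion. The step needs head-to-head regiochemistry (methylidene carbon next to the α-carbon), which the substrate pair secures because only bonding at the central allene carbon gives an allyl-stabilised biradical, and it needs that facial selectivity, because C3 and C6 relay this configuration to C4 before they are themselves erased. Irradiation above 330 nm at −78 °C, where only the enone absorbs strongly, limits secondary acyl-shift photochemistry of the β,γ-unsaturated ketone product.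

Step 4
Reactants: 5 (1S,4S,6R)-4,6-dimethyl-8-methylidenebicyclo[4.2.0]octan-2-one
Product: 7 5,7-dimethyl-2-oxaspiro[bicyclo[5.2.0]nonane-9,2'-oxiran]-3-one (oxirane oxygen on the convex face; lactone oxygen on the cyclobutane methine), via spiro-epoxy ketone 6 (not isolated)
Conditions: mCPBA (2.5 equiv), NaHCO3, CH2Cl2, 0 → 25 °C
Reagents that add atoms: meta-chloroperbenzoic acid (mCPBA), O=C(OO)c1cccc(Cl)c1
Why: Prilezhaev epoxidation of the strained 1,1-disubstituted alkene from the convex face of the cis-fused bicycle (the face of the ring-fusion hydrogen, away from the six-membered ring) sets C4 with its oxygen exo, and the following Baeyer–Villiger oxidation inserts oxygen on the more substituted (methine) side with retention, which puts the future hemiketal oxygen on C3 and turns the temporary carbocycle into a seven-membered lactone.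

Step 5
Reactants: 7 5,7-dimethyl-2-oxaspiro[bicyclo[5.2.0]nonane-9,2'-oxiran]-3-one
Product: 9 5-methyl-5-[(2R)-2-methylpent-4-en-1-yl]-1-oxaspiro[2.3]hexan-4-ol (hydroxyl trans to the oxirane oxygen), via lactol 8 (not isolated)
Conditions: iBu2AlH (1.1 equiv), CH2Cl2, −78 °C; then Ph3P=CH2 [Ph3PCH3Br, KN(SiMe3)2], THF, −78 → 25 °C
Reagents that add atoms: methyltriphenylphosphonium bromide, C[P+](c1ccccc1)(c1ccccc1)c1ccccc1.[Br-]
Why: Low-temperature half-reduction of the lactone to the lactol and Wittig methylenation of its open hydroxy-aldehyde form; no stereocentre is created and the epoxide should survive at these temperatures.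

Step 6
Reactants: 9 5-methyl-5-[(2R)-2-methylpent-4-en-1-yl]-1-oxaspiro[2.3]hexan-4-ol
Product: 10 2,4-dimethyl-4-[(2R)-2-methylpent-4-en-1-yl]cyclobutane-1,2-diol (1,2-trans diol; 2-hydroxyl cis to the 4-methyl)
Conditions: LiAlH4, Et2O, 0 → 25 °C
Reagents that add atoms: none
Why: Hydride opens the spiro-epoxide at its unhindered CH2 terminus (SN2 reductive epoxide opening), so the C4–O bond is untouched, the tertiary alcohol keeps the configuration set in step 4 and the CH2 becomes the C4 methyl group.

Step 7
Reactants: 11 but-2-yn-1-ylbenzene
Product: 13 (E)-(3-iodobut-2-en-1-yl)benzene, via alkenylzirconocene 12 (not isolated)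
Conditions: Cp2Zr(H)Cl (1.5 equiv), THF, 25 → 40 °C; then I2, 0 °C
Reagents that add atoms: iodine, II
Why: syn-Hydrozirconation puts zirconium on the less hindered, methyl-bearing alkyne carbon (equilibration with a slight excess of the hydride), and iodinolysis with retention gives the (E)-vinyl iodide; the alkene geometry follows from the syn addition.

Step 8
Reactants: 10 2,4-dimethyl-4-[(2R)-2-methylpent-4-en-1-yl]cyclobutane-1,2-diol; 13 (E)-(3-iodobut-2-en-1-yl)benzene
Product: 15 4-[(2R,6E)-2,6-dimethyl-8-phenyloct-6-en-1-yl]-2,4-dimethylcyclobutane-1,2-diol (ring configuration as in 10), via B-alkyl-9-BBN adduct 14 (not isolated)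
Conditions: 9-BBN-H (3 equiv), THF, 25 °C; then 13, Pd(dppf)Cl2 (5 mol %), AsPh3, Cs2CO3, DMF/H2O, 25 °C
Reagents that add atoms: none
Why: Anti-Markovnikov hydroboration of the terminal alkene and B-alkyl Suzuki–Miyaura coupling, which retains the vinyl iodide geometry; no new stereocentre, the (E)-alkene is carried over from 13.

Step 9
Reactants: 15 4-[(2R,6E)-2,6-dimethyl-8-phenyloct-6-en-1-yl]-2,4-dimethylcyclobutane-1,2-diol
Product: 16 4-[(2R,6E)-2,6-dimethyl-8-phenyloct-6-en-1-yl]-2-hydroxy-2,4-dimethylcyclobutan-1-one (2-hydroxyl cis to the 4-methyl)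
Conditions: IBX, DMSO, 25 °C
Reagents that add atoms: none
Why: IBX oxidation takes the secondary cyclobutanol to the cyclobutanone without cleaving the 1,2-diol and leaves the tertiary alcohol; the C3 stereocentre is deliberately erased here.

Step 10
Reactants: 16 4-[(2R,6E)-2,6-dimethyl-8-phenyloct-6-en-1-yl]-2-hydroxy-2,4-dimethylcyclobutan-1-one
Product: 17 3-[(2R,6E)-2,6-dimethyl-8-phenyloct-6-en-1-yl]-1,3-dimethyl-2-oxocyclobutyl acetate
Conditions: Ac2O, DMAP (cat.), Et3N, CH2Cl2, 25 °C
Reagents that add atoms: acetic anhydride, CC(=O)OC(C)=O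
Why: DMAP-catalysed acyl transfer (Steglich-type acylation) onto the tertiary α-hydroxy ketone; no stereocentre is affected.

Step 11
Reactants: 17 3-[(2R,6E)-2,6-dimethyl-8-phenyloct-6-en-1-yl]-1,3-dimethyl-2-oxocyclobutyl acetate
Product: 18 6-[(2R,6E)-2,6-dimethyl-8-phenyloct-6-en-1-yl]-5-hydroxy-1,6-dimethyl-2-oxabicyclo[3.2.0]heptan-3-one (cis-fused; 6-methyl on the face of the lactone ring)
Conditions: LiN(SiMe3)2 (1.1 equiv), THF, −78 °C; AcOH quench
Reagents that add atoms: none
Why: Intramolecular aldol addition of the acetate enolate (the only enolisable site, both α-carbons of the cyclobutanone being quaternary) to the adjacent strained ketone; the 5-exo-trig closure can only give the cis-fused γ-lactone, which sets C3 with its hydroxyl cis to the C4 methyl.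

Step 12
Reactants: 18 6-[(2R,6E)-2,6-dimethyl-8-phenyloct-6-en-1-yl]-5-hydroxy-1,6-dimethyl-2-oxabicyclo[3.2.0]heptan-3-one
Product: 20 target peroxyhemiketal lactone CNP0361739.2, via hydroperoxy keto lactone 19 (not isolated)
Conditions: Co(acac)2 (20 mol %), O2 (1 atm), MeCN, 25–40 °C; chromatography
Reagents that add atoms: dioxygen, O=O
Why: Co(acac)2/O2 oxidative ring expansion of a cyclobutanol to a 1,2-dioxan-3-ol: the cobalt-generated alkoxy radical undergoes strain-driven β-scission of the C3–C6 bond (expected over the ring-fusion bond C3–C4, whose acyloxy oxygen is electron-poor and held in the lactone plane, where it cannot stabilise a radical developing in that plane), the tertiary C6 radical captures O2, and the hydroperoxide closes on the C3 ketone to the cis-fused peroxyhemiketal, which fixes C3; O2 capture at the acyclic radical is not expected to be face-selective, so the C6 configuration is secured by chromatographic separation of the two C6 epimers.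

**Compound list**

1 | 3-methylpentanedioic acid | CC(CC(O)=O)CC(O)=O | starting material
2 | 4-methylheptane-2,6-dione | CC(=O)CC(C)CC(C)=O | intermediate
3 | (S)-3,5-dimethylcyclohex-2-en-1-one | CC1=CC(=O)C[C@@H](C)C1 | intermediate
4 | propadiene (allene) | C=C=C | starting material
5 | (1S,4S,6R)-4,6-dimethyl-8-methylidenebicyclo[4.2.0]octan-2-one | O=C1C[C@@H](C)C[C@]2(C)CC(=C)[C@H]12 | intermediate
6 | 4,6-dimethylspiro[bicyclo[4.2.0]octane-8,2'-oxiran]-2-one, oxirane O on the convex face | O=C1C[C@@H](C)C[C@]2(C)C[C@]3(CO3)[C@H]12 | intermediate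
7 | 5,7-dimethyl-2-oxaspiro[bicyclo[5.2.0]nonane-9,2'-oxiran]-3-one | O=C1C[C@@H](C)C[C@]2(C)C[C@]3(CO3)[C@@H]2O1 | intermediate
8 | lactol of 7 (3-hydroxy, anomer mixture) | OC1C[C@@H](C)C[C@]2(C)C[C@]3(CO3)[C@@H]2O1 | intermediate
9 | 5-methyl-5-[(2R)-2-methylpent-4-en-1-yl]-1-oxaspiro[2.3]hexan-4-ol | C=CC[C@@H](C)C[C@]1(C)C[C@]2(CO2)[C@@H]1O | intermediate
10 | 2,4-dimethyl-4-[(2R)-2-methylpent-4-en-1-yl]cyclobutane-1,2-diol (trans diol, 2-OH cis to 4-CH3) | C=CC[C@@H](C)C[C@]1(C)C[C@@](C)(O)[C@@H]1O | intermediate
11 | but-2-yn-1-ylbenzene | CC#CCc1ccccc1 | starting material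
12 | (E)-chlorobis(cyclopentadienyl)(4-phenylbut-2-en-2-yl)zirconium | C/C(=C\Cc1ccccc1)[Zr](Cl)(C1C=CC=C1)C1C=CC=C1 | intermediate
13 | (E)-(3-iodobut-2-en-1-yl)benzene | C/C(I)=C\Cc1ccccc1 | intermediate
14 | B-alkyl-9-BBN adduct of 10 | C(CC[C@@H](C)C[C@]1(C)C[C@@](C)(O)[C@@H]1O)B1C2CCCC1CCC2 | intermediate
15 | 4-[(2R,6E)-2,6-dimethyl-8-phenyloct-6-en-1-yl]-2,4-dimethylcyclobutane-1,2-diol | C/C(=C\Cc1ccccc1)CCC[C@@H](C)C[C@]1(C)C[C@@](C)(O)[C@@H]1O | intermediate
16 | 4-[(2R,6E)-2,6-dimethyl-8-phenyloct-6-en-1-yl]-2-hydroxy-2,4-dimethylcyclobutan-1-one | C/C(=C\Cc1ccccc1)CCC[C@@H](C)C[C@]1(C)C[C@@](C)(O)C1=O | intermediate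
17 | 3-[(2R,6E)-2,6-dimethyl-8-phenyloct-6-en-1-yl]-1,3-dimethyl-2-oxocyclobutyl acetate | C/C(=C\Cc1ccccc1)CCC[C@@H](C)C[C@]1(C)C[C@@](C)(OC(C)=O)C1=O | intermediate
18 | 6-[(2R,6E)-2,6-dimethyl-8-phenyloct-6-en-1-yl]-5-hydroxy-1,6-dimethyl-2-oxabicyclo[3.2.0]heptan-3-one (cis-fused) | C/C(=C\Cc1ccccc1)CCC[C@@H](C)C[C@]1(C)C[C@@]2(C)OC(=O)C[C@@]12O | intermediate
19 | (5R)-5-[(2R,4R,8E)-2-hydroperoxy-2,4,8-trimethyl-10-phenyldec-8-en-1-yl]-5-methylfuran-2,4(3H,5H)-dione | C/C(=C\Cc1ccccc1)CCC[C@@H](C)C[C@@](C)(OO)C[C@@]1(C)OC(=O)CC1=O | intermediate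
20 | target peroxyhemiketal lactone CNP0361739.2 | C/C(=C\Cc1ccccc1)CCC[C@@H](C)C[C@]1(C)C[C@@]2(C)OC(=O)C[C@@]2(O)OO1 | target

**Step count and risks**

Total steps: 12. Longest linear sequence: 11 steps (steps 1–6 and 8–12; step 7 is the side branch).

Steps most likely to fail:

Step 12. What may go wrong: fragmentation of the alkoxy radical at the ring-fusion bond C3–C4 instead of C3–C6, slow radical generation at the hindered tertiary alcohol, and oxygen capture at C6 without facial preference. The fallback replaces the radical C–C cleavage by an ionic oxygen insertion and an ionic peroxide closure, so that migratory aptitude instead of radical stability decides which bond breaks. It sets out from acetoxy ketone 17. Baeyer–Villiger oxidation with bis(trimethylsilyl) peroxide and catalytic TMSOTf in CH2Cl2 at low temperature (conditions that spare the trisubstituted alkene) should move the alkyl-substituted quaternary carbon C6, rather than the acetoxy-bearing C4, onto oxygen with retention and give the γ-lactone F1. LiN(SiMe3)2 in THF at −78 °C then turns the acetate enolate onto the lactone carbonyl (intramolecular Claisen-type acylation) to give the bicyclic hemiketal F2, the mono-oxygen analogue of the target with a tetrahydrofuran in place of the dioxane. Perhydrolysis with ethereal H2O2 and catalytic H2SO4 (hemiketal exchange, ionisation of the tertiary C6–O bond and capture by the hydroperoxide, the classical route from tertiary carbinols to tertiary hydroperoxides) comes back to the route at target 20, again as a pair of C6 epimers to be separated.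

Step 4. What may go wrong: migration of the ring CH2 instead of the cyclobutyl methine in the Baeyer–Villiger stage, because the methine is deactivated by the new β-oxygen, and acid-induced ring enlargement of the oxaspirohexane by 3-chlorobenzoic acid. The fallback changes the order and the way in which the C4 oxygen is introduced. It sets out from photoadduct 5. Baeyer–Villiger oxidation with bis(trimethylsilyl) peroxide/TMSOTf, which leaves C=C bonds alone and in which the migrating methine is allylic, should give the methylidene lactone F3. Mukaiyama hydration (Mn(dpm)3, PhSiH3, O2, iPrOH) adds hydrogen to the CH2 terminus and hydroxyl to C4 from the convex face to give the hydroxy lactone F4. iBu2AlH reduction and Wittig methylenation as in step 5 come back to the route at diol 10.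

Step 3. What may go wrong: insufficient facial bias from the single ring methyl group, some head-to-tail adduct, and secondary photochemistry of the β,γ-unsaturated ketone. The fallback builds the same cyclobutane thermally under the control of two substituents. It sets out from enone 3. Luche reduction (NaBH4, CeCl3·7H2O, MeOH) should give the cis allylic alcohol F5, which is silylated (TBSCl, imidazole) to the silyl ether F6. [2+2] Cycloaddition of the keteniminium salt made from N,N-dimethylacetamide, Tf2O and 2,4,6-collidine, anti to both the silyloxy and the methyl group and with the iminium carbon bonding to the less substituted alkene carbon, gives after aqueous hydrolysis the cyclobutanone F7. Wittig methylenation gives the methylidene silyl ether F8, Bu4NF the alcohol F9, and Dess–Martin oxidation comes back to the route at photoadduct 5.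

**Further compounds**

F1 | step 12 | 3-acetoxy-5-[(2R,6E)-2,6-dimethyl-8-phenyloct-6-en-1-yl]-3,5-dimethyldihydrofuran-2(3H)-one | C/C(=C\Cc1ccccc1)CCC[C@@H](C)C[C@]1(C)C[C@@](C)(OC(C)=O)C(=O)O1
F2 | step 12 | cis-fused tetrahydrofuran hemiketal lactone (oxa analogue of the target) | C/C(=C\Cc1ccccc1)CCC[C@@H](C)C[C@]1(C)C[C@@]2(C)OC(=O)C[C@@]2(O)O1
F3 | step 4 | 5,7-dimethyl-9-methylidene-2-oxabicyclo[5.2.0]nonan-3-one | O=C1C[C@@H](C)C[C@]2(C)CC(=C)[C@@H]2O1
F4 | step 4 | 9-hydroxy-5,7,9-trimethyl-2-oxabicyclo[5.2.0]nonan-3-one (hydroxyl on the convex face) | O=C1C[C@@H](C)C[C@]2(C)C[C@@](C)(O)[C@@H]2O1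
F5 | step 3 | (1S,5S)-3,5-dimethylcyclohex-2-en-1-ol (cis) | CC1=C[C@@H](O)C[C@@H](C)C1
F6 | step 3 | tert-butyldimethylsilyl ether of F5 | CC1=C[C@@H](O[Si](C)(C)C(C)(C)C)C[C@@H](C)C1
F7 | step 3 | 2-(tert-butyldimethylsilyloxy)-4,6-dimethylbicyclo[4.2.0]octan-8-one (cis-fused, four-membered ring anti to OSi and CH3) | O=C1C[C@@]2(C)C[C@H](C)C[C@H](O[Si](C)(C)C(C)(C)C)[C@@H]12
F8 | step 3 | tert-butyldimethylsilyl ether of 4,6-dimethyl-8-methylidenebicyclo[4.2.0]octan-2-ol | C=C1C[C@@]2(C)C[C@H](C)C[C@H](O[Si](C)(C)C(C)(C)C)[C@@H]12
F9 | step 3 | 4,6-dimethyl-8-methylidenebicyclo[4.2.0]octan-2-ol | C=C1C[C@@]2(C)C[C@H](C)C[C@H](O)[C@@H]12
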